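**Plan**
- Retrosynthesis: the last cut frees the four phenols (three benzyl ethers and the C5 methyl ether, which is peri to the C4 carbonyl). The O1–C2 bond of ring C is then opened to a 2'-hydroxy-α-benzyloxychalcone. Finally C4–C4a and O1–C8a are cut together, giving a tetramethoxybenzyne and an α-benzyloxycinnamic acid.
- Enabling feature: ring A is hexasubstituted, C4a (acyl) and C8a (oxygen) are neighbours, and the four carbons C5–C8 all carry oxygen. A symmetrical 3,4,5,6-tetramethoxybenzyne can therefore deliver the whole of ring A with no regiochemical choice, and C5 is told apart afterwards by its peri relation to C4=O.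
- Forward: ring A is elaborated from a bought aromatic to the ortho-silylaryl triflate, and ring B arrives in 3,4-bis(benzyloxy)benzaldehyde. The C2–C3 bond comes from condensation with a benzyloxyacetate, the aryne insertion joins ring A to the three-carbon chain, and ring C closes last by oxidative O1–C2 bond formation.
- Stereochemistry: the target has no stereocentre. The only stereo-element on the way, the Z alkene of the acid and of the chalcone, disappears when C2=C3 becomes part of ring C.

Key step: step 7

Remark on the chemistry: the Z geometry of the acrylate (aryl trans to the carbonyl group) is assumed as the thermodynamic outcome of the condensation. It does not affect the target, since either alkene isomer would lead to the same flavone.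

**Step 1**
Reactants: 1 2,3,4-trimethoxybenzaldehyde
Product: 3 2,3,4-trimethoxyphenol, via 2,3,4-trimethoxyphenyl formate 2 (not isolated)
Conditions: 30% aq H2O2, cat. H2SO4, MeOH, rt
Reagents that add atoms: hydrogen peroxide, OO
Why: Acid-catalysed Dakin (Baeyer–Villiger-type) oxidation, in which the electron-rich aryl group migrates to oxygen in the hydroperoxide adduct and the aryl formate 2 is methanolysed in the same flask to the phenol.

**Step 2**
Reactants: 3 2,3,4-trimethoxyphenol
Product: 4 1,2,3,4-tetramethoxybenzene
Conditions: MeI, K2CO3, acetone, reflux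
Reagents that add atoms: iodomethane, CI
Why: Williamson ether synthesis on a phenoxide that is the only nucleophilic site in the molecule.

**Step 3**
Reactants: 4 1,2,3,4-tetramethoxybenzene
Product: 7 2,3,4,5-tetramethoxyphenol, via (2,3,4,5-tetramethoxyphenyl)lithium 5 (not isolated), via lithium trimethoxy(2,3,4,5-tetramethoxyphenyl)borate 6 (not isolated)
Conditions: n-BuLi, TMEDA, THF, 0 °C; B(OMe)3, −78 °C → rt; AcOH, 30% aq H2O2, 0 °C → rt
Reagents that add atoms: hydrogen peroxide, OO
Why: Directed ortho-metalation next to a methoxy group (the two free positions are equivalent), borylation of the aryllithium and oxidative 1,2-shift of the aryl group from boron to oxygen should place the hydroxyl on one of the two unsubstituted carbons.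

**Step 4**
Reactants: 7 2,3,4,5-tetramethoxyphenol
Product: 8 2-bromo-3,4,5,6-tetramethoxyphenol
Conditions: NBS, CH2Cl2, −78 → 0 °C
Reagents that add atoms: N-bromosuccinimide, O=C1CCC(=O)N1Br
Why: Electrophilic aromatic bromination can occur only at the single unsubstituted carbon, which is ortho to the hydroxyl, and the cold anhydrous medium should hold back oxidation of the electron-rich phenol to a quinone.

**Step 5**
Reactants: 8 2-bromo-3,4,5,6-tetramethoxyphenol
Product: 12 3,4,5,6-tetramethoxy-2-(trimethylsilyl)phenyl trifluoromethanesulfonate, via (2-bromo-3,4,5,6-tetramethoxyphenoxy)trimethylsilane 9 (not isolated), via {3,4,5,6-tetramethoxy-2-[(trimethylsilyl)oxy]phenyl}lithium 10 (not isolated), via lithium 2,3,4,5-tetramethoxy-6-(trimethylsilyl)phenolate 11 (not isolated)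
Conditions: HMDS, THF, reflux, then evaporation; n-BuLi, THF, −100 → −78 °C; Tf2O, −100 °C → rt
Reagents that add atoms: hexamethyldisilazane, C[Si](C)(C)N[Si](C)(C)C; trifluoromethanesulfonic anhydride, O=S(=O)(OS(=O)(=O)C(F)(F)F)C(F)(F)F
Why: O-silylation, bromine–lithium exchange and anionic 1,3 O→C silyl shift (retro-Brook rearrangement) should put silicon on the carbon that carried bromine, and the lithium phenolate released is trapped as its triflate, which is the standard one-flask route to ortho-silylaryl triflates.

**Step 6**
Reactants: 13 3,4-bis(benzyloxy)benzaldehyde; 14 methyl 2-(benzyloxy)acetate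
Product: 16 (Z)-2-(benzyloxy)-3-[3,4-bis(benzyloxy)phenyl]acrylic acid, via methyl (Z)-2-(benzyloxy)-3-[3,4-bis(benzyloxy)phenyl]acrylate 15 (not isolated)
Conditions: NaOMe, MeOH–THF, reflux; then aq NaOH, reflux; aq HCl, 0 °C
Reagents that add atoms: sodium hydroxide, [Na+].[OH-]
Why: Aldol condensation of the alkoxyacetate enolate with the non-enolisable aldehyde (Claisen–Schmidt type, E1cB loss of water) should give the thermodynamically favoured Z cinnamate, and hydroxide then saponifies the methyl ester without touching the benzyl ethers.

**Step 7**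
Reactants: 12 3,4,5,6-tetramethoxy-2-(trimethylsilyl)phenyl trifluoromethanesulfonate; 16 (Z)-2-(benzyloxy)-3-[3,4-bis(benzyloxy)phenyl]acrylic acid
Product: 19 (Z)-2-(benzyloxy)-3-[3,4-bis(benzyloxy)phenyl]-1-(2-hydroxy-3,4,5,6-tetramethoxyphenyl)prop-2-en-1-one, via 3,4,5,6-tetramethoxybenzyne 17 (not isolated), via 2-caesio-3,4,5,6-tetramethoxyphenyl (Z)-2-(benzyloxy)-3-[3,4-bis(benzyloxy)phenyl]acrylate 18 (not isolated)
Conditions: CsF (4 equiv), 12 (1.5 equiv), THF, 125 °C, sealed tube; aq NH4Cl
Reagents that add atoms: none
Why: Fluoride attacks silicon in 12 and triflate leaves, releasing the symmetrical aryne 17; the caesium carboxylate of 16 adds through oxygen to one aryne carbon, and the aryl anion 18, held ortho to the acyloxy group, attacks its own ester carbonyl through a four-membered transition state whose collapse breaks the acyl C–O bond and gives the phenoxide of ketone 19, so that O–C8a and C4–C4a (flavone numbering) are both made in one operation. The closest known reaction type is the CsF-mediated insertion of arynes into the C–O bond of carboxylic acids, which converts benzoic and cinnamic acids into ortho-hydroxyaryl ketones in hot THF. No ring is closed and no stereocentre is created; the Z alkene of 16 is carried over unchanged, and should part of 19 go on to the corresponding 3-benzyloxyflavanone by 6-endo oxa-Michael addition under the basic conditions, that material would be oxidised to the same flavone in step 8. Regioselectivity is not an issue because the two aryne carbons of 17 are equivalent, each flanked by a methoxy group whose inductive effect also stabilises the developing aryl anion. The selectivity that matters is acyl shift over protonation of 18 (which would stop at the aryl ester), and it is favoured by the aprotic medium, the excess of CsF that keeps the acid as its carboxylate, the high temperature and the proximity of the ester carbonyl. The product phenoxide is flanked by the acyl group and a methoxy group and is chelated to the ketone, which should protect it from arylation by a second aryne.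

**Step 8**
Reactants: 19 (Z)-2-(benzyloxy)-3-[3,4-bis(benzyloxy)phenyl]-1-(2-hydroxy-3,4,5,6-tetramethoxyphenyl)prop-2-en-1-one
Product: 20 3-(benzyloxy)-2-[3,4-bis(benzyloxy)phenyl]-5,6,7,8-tetramethoxy-4H-chromen-4-one
Conditions: I2 (0.1 equiv), DMSO, 130 °C; aq Na2S2O3
Reagents that add atoms: none
Why: Iodine-catalysed oxidative cyclisation of a 2'-hydroxychalcone, in which 6-endo addition of the phenol oxygen to C2 and loss of HI give the chromone while DMSO reoxidises iodide, under conditions that benzyl and methyl aryl ethers are known to survive.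

**Step 9**
Reactants: 20 3-(benzyloxy)-2-[3,4-bis(benzyloxy)phenyl]-5,6,7,8-tetramethoxy-4H-chromen-4-one
Product: 21 3,5,3',4'-tetrahydroxy-6,7,8-trimethoxyflavone (2-(3,4-dihydroxyphenyl)-3,5-dihydroxy-6,7,8-trimethoxy-4H-chromen-4-one)
Conditions: BCl3 (1 M in CH2Cl2, excess), pentamethylbenzene, CH2Cl2, −78 → 0 °C; MeOH, then aq HCl
Reagents that add atoms: none
Why: Lewis-acid ether cleavage, in which BCl3 removes the three benzyl ethers at low temperature with pentamethylbenzene trapping the benzyl cations, and cleaves the C5 methyl ether selectively through its six-membered boron chelate with the C4 carbonyl, while the unchelated methyl ethers at C6, C7 and C8 should remain.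

**Compound list**
1 | 2,3,4-trimethoxybenzaldehyde | COc1ccc(C=O)c(OC)c1OC | starting material
2 | 2,3,4-trimethoxyphenyl formate | COc1ccc(OC=O)c(OC)c1OC | intermediate (not isolated)
3 | 2,3,4-trimethoxyphenol | COc1ccc(O)c(OC)c1OC | intermediate
4 | 1,2,3,4-tetramethoxybenzene | COc1ccc(OC)c(OC)c1OC | intermediate
5 | (2,3,4,5-tetramethoxyphenyl)lithium | [Li]c1cc(OC)c(OC)c(OC)c1OC | intermediate (not isolated)
6 | lithium trimethoxy(2,3,4,5-tetramethoxyphenyl)borate | [Li+].CO[B-](OC)(OC)c1cc(OC)c(OC)c(OC)c1OC | intermediate (not isolated)
7 | 2,3,4,5-tetramethoxyphenol | COc1cc(O)c(OC)c(OC)c1OC | intermediate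
8 | 2-bromo-3,4,5,6-tetramethoxyphenol | COc1c(Br)c(O)c(OC)c(OC)c1OC | intermediate
9 | (2-bromo-3,4,5,6-tetramethoxyphenoxy)trimethylsilane | COc1c(Br)c(O[Si](C)(C)C)c(OC)c(OC)c1OC | intermediate (not isolated)
10 | {3,4,5,6-tetramethoxy-2-[(trimethylsilyl)oxy]phenyl}lithium | [Li]c1c(OC)c(OC)c(OC)c(OC)c1O[Si](C)(C)C | intermediate (not isolated)
11 | lithium 2,3,4,5-tetramethoxy-6-(trimethylsilyl)phenolate | [Li+].COc1c([Si](C)(C)C)c([O-])c(OC)c(OC)c1OC | intermediate (not isolated)
12 | 3,4,5,6-tetramethoxy-2-(trimethylsilyl)phenyl trifluoromethanesulfonate | COc1c(OC)c(OC)c(OS(=O)(=O)C(F)(F)F)c([Si](C)(C)C)c1OC | intermediate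
13 | 3,4-bis(benzyloxy)benzaldehyde | O=Cc1ccc(OCc2ccccc2)c(OCc2ccccc2)c1 | starting material
14 | methyl 2-(benzyloxy)acetate | COC(=O)COCc1ccccc1 | starting material
15 | methyl (Z)-2-(benzyloxy)-3-[3,4-bis(benzyloxy)phenyl]acrylate | COC(=O)/C(OCc1ccccc1)=C/c1ccc(OCc2ccccc2)c(OCc2ccccc2)c1 | intermediate (not isolated)
16 | (Z)-2-(benzyloxy)-3-[3,4-bis(benzyloxy)phenyl]acrylic acid | O=C(O)/C(OCc1ccccc1)=C/c1ccc(OCc2ccccc2)c(OCc2ccccc2)c1 | intermediate
17 | 3,4,5,6-tetramethoxybenzyne | COC1=C(OC)C(OC)=C(OC)C#C1 | intermediate (not isolated)
18 | 2-caesio-3,4,5,6-tetramethoxyphenyl (Z)-2-(benzyloxy)-3-[3,4-bis(benzyloxy)phenyl]acrylate | [Cs]c1c(OC)c(OC)c(OC)c(OC)c1OC(=O)/C(OCc2ccccc2)=C/c2ccc(OCc3ccccc3)c(OCc3ccccc3)c2 | intermediate (not isolated)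
19 | (Z)-2-(benzyloxy)-3-[3,4-bis(benzyloxy)phenyl]-1-(2-hydroxy-3,4,5,6-tetramethoxyphenyl)prop-2-en-1-one | COc1c(OC)c(OC)c(C(=O)/C(OCc2ccccc2)=C/c2ccc(OCc3ccccc3)c(OCc3ccccc3)c2)c(O)c1OC | intermediate
20 | 3-(benzyloxy)-2-[3,4-bis(benzyloxy)phenyl]-5,6,7,8-tetramethoxy-4H-chromen-4-one | COc1c(OC)c(OC)c2c(=O)c(OCc3ccccc3)c(-c3ccc(OCc4ccccc4)c(OCc4ccccc4)c3)oc2c1OC | intermediate
21 | 3,5,3',4'-tetrahydroxy-6,7,8-trimethoxyflavone | COc1c(OC)c(O)c2c(=O)c(O)c(-c3ccc(O)c(O)c3)oc2c1OC | target

**Step count**
Total: 9 steps. Longest linear sequence: 8 steps (steps 1–5, 7, 8 and 9, from compound 1); the acid 16 is made in one step (step 6) and joins at step 7.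

**Steps most likely to fail**

Step 7. The aryl anion 18 may be protonated by acid or by hydrogen fluoride species faster than it attacks the ester carbonyl, so that the sequence stops at O-arylation. Addition of the carboxylate to the hindered aryne may also be slow enough for the aryne to be lost to other pathways. The fallback sets out from bromophenol 8 and acid 16 and returns to the route at 19. Phenol 8 would be acylated with 16 (DCC, DMAP, CH2Cl2; Steglich esterification) to give 2-bromo-3,4,5,6-tetramethoxyphenyl (Z)-2-(benzyloxy)-3-[3,4-bis(benzyloxy)phenyl]acrylate F1. Treatment with t-BuLi (2 equiv) in THF at −100 °C would then effect bromine–lithium exchange. The resulting aryllithium is the lithium counterpart of 18, formed with no proton source present, and should undergo the anionic Fries-type 1,3 O→C acyl shift to give 19 after aqueous work-up. The same two bonds are formed, one at a time.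

Step 8. Closure of O1 onto C2 may be sluggish, because the α-benzyloxy group lowers the electrophilicity of C2 and the doubly ortho-substituted aryl ketone is twisted out of conjugation. Prolonged heating with iodine and HI may then erode the enol benzyl ether. The fallback sets out from 19 and returns at 20, separating ring closure from oxidation. NaOAc in refluxing EtOH should bring about the oxa-Michael closure to 3-(benzyloxy)-2-[3,4-bis(benzyloxy)phenyl]-5,6,7,8-tetramethoxychroman-4-one F2, a mixture of diastereomers whose two stereocentres are removed again. DDQ in refluxing dioxane would then dehydrogenate C2–C3 to give 20.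

Step 9. Methyl groups beyond C5 may be lost (at C6 once the C5 borate has formed, or at the hindered C7 ether) on extended exposure to BCl3, and ring B may be benzylated if cation trapping is incomplete. The fallback sets out from 20 and returns at 21, separating the two deprotections. Hydrogenolysis (H2, 10% Pd/C, EtOAc–MeOH, rt) should remove the three benzyl groups to give 2-(3,4-dihydroxyphenyl)-3-hydroxy-5,6,7,8-tetramethoxy-4H-chromen-4-one F3. Anhydrous AlCl3 in MeCN, followed by dilute aq HCl, would then cleave only the chelated C5 methyl ether, a selectivity established for 5-methoxy polymethoxyflavones.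

**Further compounds**
F1 | step 7 | 2-bromo-3,4,5,6-tetramethoxyphenyl (Z)-2-(benzyloxy)-3-[3,4-bis(benzyloxy)phenyl]acrylate | COc1c(Br)c(OC(=O)/C(OCc2ccccc2)=C/c2ccc(OCc3ccccc3)c(OCc3ccccc3)c2)c(OC)c(OC)c1OC
F2 | step 8 | 3-(benzyloxy)-2-[3,4-bis(benzyloxy)phenyl]-5,6,7,8-tetramethoxychroman-4-one (racemic mixture of diastereomers) | COc1c(OC)c(OC)c2C(=O)C(OCc3ccccc3)C(c3ccc(OCc4ccccc4)c(OCc4ccccc4)c3)Oc2c1OC
F3 | step 9 | 2-(3,4-dihydroxyphenyl)-3-hydroxy-5,6,7,8-tetramethoxy-4H-chromen-4-one | COc1c(OC)c(OC)c2c(=O)c(O)c(-c3ccc(O)c(O)c3)oc2c1OC
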